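**Plan**
- Retrosynthesis: the lactol O–C bond to a chiral photolabile acetal auxiliary and the salicyl-alcohol acetonide are cut last; then the depsidone ester C(=O)–O bond (lactonisation) and the diaryl ether C–O bond (SNAr) are cut, giving ring A fluoride 25 and ring B phenol 18.
- In ring B the CH2OH carbon is cut next (ortho-hydroxymethylation), and then both exocyclic C–C bonds of the hydroxyphthalide (aryl–C=O and aryl–CH(OH)) are cut in one disconnection.
- Enabling feature: in ring B the free phenol oxygen stands para to the diaryl-ether oxygen (hydroquinone pattern). The ring is therefore a p-quinone monoketal in disguise, whose only unsubstituted enone CH=CH consists of the two carbons that carry the lactone carbonyl and the lactol carbon. The O=C–O–CH(OH) unit of the lactone corresponds to a (phenylsulfonyl)methyl carbonate.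
- Forward: isovanillin → monoketal 5 (3 steps); Michael/Dieckmann/fragmentation/aromatisation with 8 gives benzoate 11; pseudo-ester formation, O-demethylation, hydroxymethylation and acetonide formation give 18; SNAr with 25, deallylation and closure of the seven-membered lactone follow, then deprotection.
- Stereochemistry: the single stereocentre (lactol carbon, S) is held as a mixed acetal with (S)-1-(2-nitrophenyl)ethanol; the epimers are separated at 28, and photolysis breaks the auxiliary's O–C bond, not the acetal carbon.

Key step: step 5

Remark: the lactol carbon is a hemiacetal that can epimerise through the ring-opened 2-formylbenzoic acid form, so it is carried as a mixed acetal and set free only in the last step under neutral conditions; its configurational stability in solution is not assumed.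

Step 1
Reactants: 1 isovanillin (3-hydroxy-4-methoxybenzaldehyde)
Product: 2 3-(allyloxy)-4-methoxybenzaldehyde
Conditions: allyl bromide, K2CO3, DMF, 60 °C
Reagents that add atoms: allyl bromide, C=CCBr
Why: Williamson ether synthesis on the only phenol; the allyl ether masks the future ester oxygen of ring B and is removable later under neutral Pd(0) conditions.

Step 2
Reactants: 2 3-(allyloxy)-4-methoxybenzaldehyde
Product: 4 3-(allyloxy)-4-methoxyphenol, via aryl formate 3 (not isolated)
Conditions: mCPBA, CH2Cl2, 0 °C to rt; then K2CO3 (cat.), MeOH, rt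
Reagents that add atoms: mCPBA, OOC(=O)c1cccc(Cl)c1
Why: Baeyer–Villiger (Dakin-type) oxidation, in which the electron-rich aryl group migrates and the formate is methanolysed, should give the phenol para to the methoxy group.

Step 3
Reactants: 4 3-(allyloxy)-4-methoxyphenol
Product: 5 3-(allyloxy)-4,4-dimethoxycyclohexa-2,5-dien-1-one
Conditions: PhI(OAc)2, MeOH, 0 °C
Reagents that add atoms: methanol, CO
Why: hypervalent-iodine oxidative dearomatisation of a p-methoxyphenol; methanol adds at the para carbon and gives the p-quinone monoketal.

Step 4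
Reactants: 6 sodium benzenesulfinate; 7 chloromethyl methyl carbonate
Product: 8 methyl (phenylsulfonyl)methyl carbonate
Conditions: NaI (cat.), DMF, rt
Reagents that add atoms: none
Why: SN2 S-alkylation of the sulfinate by the chloromethyl carbonate (iodide catalysis), the way alkoxymethyl sulfones are made from sulfinates and α-chloro ethers.

Step 5
Reactants: 5 3-(allyloxy)-4,4-dimethoxycyclohexa-2,5-dien-1-one; 8 methyl (phenylsulfonyl)methyl carbonate
Product: 11 methyl 4-(allyloxy)-2-formyl-6-hydroxy-3-methoxybenzoate, via Michael adduct 9 (not isolated), via keto ester aldehyde 10 (not isolated)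
Conditions: LiHMDS (2.2 equiv) added to 5 + 8, THF, −78 to 0 °C; aq. HCl
Reagents that add atoms: none
Why: Proposed new method: the sulfonyl-stabilised carbanion of 8 adds 1,4 to the unsubstituted enone carbon C5 of 5 (9), the resulting ketone enolate acylates itself on the carbonate carbonyl through a transient five-membered ring, the tetrahedral intermediate opens by C–O cleavage to an α-sulfonyl alkoxide that expels benzenesulfinate to give the aldehyde (10), and base-mediated loss of methanol from the ketal aromatises the ring to the phenoxide of 11. The closest known reaction type is the Hauser–Kraus annulation of 3-(phenylsulfonyl)phthalide anions with quinone monoketals, which runs through the same Michael addition, Dieckmann-type acylation, C–O fragmentation, sulfinate loss and methanol loss; new here are the acyclic one-carbon donor and a carbonate instead of a benzoate as the acylating group. No ring of the product is closed: the transient ring forms by 5-(enolexo)-exo-trig attack and is reopened, and the benzene ring arises by elimination. No stereocentre persists, since the sp3 centres of 9 and 10 are lost on aromatisation. The step needs regioselective conjugate addition and a defined direction of collapse: the 3-allyloxy group turns the other enone into a deactivated vinylogous ester so that only C5 is attacked, which puts CHO next to the former ketal carbon (future diaryl-ether oxygen) and CO2Me next to the former carbonyl (future free phenol), and the sulfonyl-stabilised alkoxide is a much better leaving group than methoxide; the main hazard, a 1,2-shift of the carbonate group in the free carbanion, is limited by deprotonating 8 at −78 °C with the acceptor present.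

Step 6
Reactants: 11 methyl 4-(allyloxy)-2-formyl-6-hydroxy-3-methoxybenzoate; 12 (S)-1-(2-nitrophenyl)ethanol
Product: 13 5-(allyloxy)-7-hydroxy-4-methoxy-3-[(1S)-1-(2-nitrophenyl)ethoxy]isobenzofuran-1(3H)-one (both C3 epimers)
Conditions: TsOH·H2O (cat.), toluene, reflux, 5 Å sieves (removal of MeOH)
Reagents that add atoms: none
Why: acid-catalysed conversion of the normal ester of a 2-formylbenzoate into its pseudo-ester (hemiacetal formation with 12, then lactonisation with loss of methanol); the new acetal centre is not controlled and forms as both epimers, which are separated at 28.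

Step 7
Reactants: 13 pseudo-ester (C3 epimers)
Product: 15 5-(allyloxy)-4,7-dihydroxy-3-[(1S)-1-(2-nitrophenyl)ethoxy]isobenzofuran-1(3H)-one (C3 epimers), via quinone 14 (not isolated)
Conditions: PhI(OAc)2, MeCN/H2O, 0 °C; then aq. Na2S2O4
Reagents that add atoms: water, O
Why: oxidative demethylation of a p-methoxyphenol to the p-quinone followed by dithionite reduction frees the oxygen for the diaryl ether without a Lewis acid, so the allyl ether and the acetal should survive.

Step 8
Reactants: 15 hydroquinone pseudo-ester (C3 epimers)
Product: 16 cyclic phenylboronate bridging the 7-O and the new 6-CH2O group of 15 (2-phenyl-4H-1,3,2-benzodioxaborin; C3 epimers)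
Conditions: PhB(OH)2, (CH2O)n, EtCO2H (cat.), toluene, reflux, Dean–Stark
Reagents that add atoms: paraformaldehyde (as formaldehyde), C=O; phenylboronic acid, OB(O)c1ccccc1
Why: boronic-acid-templated ortho-hydroxymethylation of a phenol: the aryl boronate delivers formaldehyde to the only free ortho CH, between the 7-OH and the allyloxy carbon, while the 4-OH has no free ortho position.

Step 9
Reactants: 16 cyclic phenylboronate
Product: 18 acetonide (2,2-dimethyl-4H-1,3-benzodioxine across the 7-O and 6-CH2O) with free 4-OH (C3 epimers), via diol 17 (not isolated)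
Conditions: pinacol, 2,2-dimethoxypropane, PPTS (cat.), acetone, rt
Reagents that add atoms: 2,2-dimethoxypropane, COC(C)(C)OC
Why: boronate transesterification to pinacol frees the salicyl alcohol, which is ketalised in situ (acetonide formation), masking the chelated phenol and the CH2OH together and leaving one free phenol.

Step 10
Reactants: 19 3-fluoro-5-methylphenol
Product: 20 4-bromo-3-fluoro-5-methylphenol
Conditions: NBS, MeCN, 0 °C
Reagents that add atoms: N-bromosuccinimide, O=C1CCC(=O)N1Br
Why: electrophilic aromatic bromination para to the hydroxyl group, as found for 3,5-disubstituted phenols.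

Step 11
Reactants: 20 4-bromo-3-fluoro-5-methylphenol
Product: 21 5-(allyloxy)-2-bromo-1-fluoro-3-methylbenzene
Conditions: allyl bromide, K2CO3, acetone, reflux
Reagents that add atoms: allyl bromide, C=CCBr
Why: Williamson ether synthesis; the allyl group keeps the phenol from deactivating the later SNAr and leaves with the other allyl groups.

Step 12
Reactants: 21 5-(allyloxy)-2-bromo-1-fluoro-3-methylbenzene
Product: 23 allyl 4-(allyloxy)-2-fluoro-6-methylbenzoate, via arylmagnesium chloride 22 (not isolated)
Conditions: i-PrMgCl·LiCl, THF, 0 °C to rt; then added to allyl chloroformate, −40 °C to rt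
Reagents that add atoms: allyl chloroformate, C=CCOC(=O)Cl
Why: bromine–magnesium exchange (accelerated by the ortho fluorine, and the ortho-fluoro Grignard does not eliminate to an aryne) followed by acylation with a chloroformate; the di-ortho-substituted ester resists over-addition.

Step 13
Reactants: 23 allyl 4-(allyloxy)-2-fluoro-6-methylbenzoate
Product: 25 allyl 4-(allyloxy)-2-fluoro-3-formyl-6-methylbenzoate, via 3-magnesiated ester 24 (not isolated)
Conditions: TMPMgCl·LiCl, THF, −20 °C; then DMF; aq. NH4Cl
Reagents that add atoms: N,N-dimethylformamide, CN(C)C=O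
Why: directed magnesiation with an ester-tolerant magnesium amide at the most acidic ring CH (flanked by F and OR), then formylation with DMF.

Step 14
Reactants: 18 acetonide phenol (C3 epimers); 25 allyl 4-(allyloxy)-2-fluoro-3-formyl-6-methylbenzoate
Product: 26 diaryl ether (C3 epimers)
Conditions: K2CO3, DMF, 50 °C
Reagents that add atoms: none
Why: SNAr (addition–elimination): the fluoride is activated by an ortho-formyl and an ortho-ester group, and 18 has a single free phenol.

Step 15
Reactants: 26 diaryl ether
Product: 27 seco acid with free ring A carboxylic acid, ring A 4-OH and ring B 5-OH (C3 epimers)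
Conditions: Pd(PPh3)4 (cat.), PhSO2Na, THF/MeOH, rt; aq. HCl work-up
Reagents that add atoms: none
Why: Tsuji–Trost deallylation of the allyl ester and both aryl allyl ethers with a soft sulfinate as allyl acceptor, which does not condense with the aldehyde or open the pseudo-ester.

Step 16
Reactants: 27 seco acid
Product: 28 depsidone with acetonide and auxiliary in place, single epimer with (S) acetal carbon
Conditions: EDC·HCl, DMAP (cat.), CH2Cl2 (high dilution), 0 °C to rt; chromatographic separation of the two acetal epimers
Reagents that add atoms: none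
Why: carbodiimide lactonisation closes the seven-membered depsidone ring (7-exo-trig) onto the only phenol ortho to the ether oxygen; the acetal epimers are separated here, with the configuration to be assigned by crystallography.

Step 17
Reactants: 28 depsidone acetonide
Product: 29 depsidone with free phenol and CH2OH, auxiliary in place
Conditions: AcOH/H2O/THF, 40 °C
Reagents that add atoms: none
Why: mild acid hydrolysis of the ketal; the acyloxy acetal at the lactol carbon and the nitro-deactivated benzylic ether need much stronger acid to ionise, so the (S) centre should be kept.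

Step 18
Reactants: 29 depsidone with auxiliary
Product: 30 CNP0166154.1 (salazinic acid, (S)-lactol)
Conditions: hν (365 nm), MeCN/pH 7 buffer, 5 °C
Reagents that add atoms: none
Why: o-nitrobenzyl-type photocleavage (hydrogen abstraction by the excited nitro group, aci-nitro form, hemiketal collapse) breaks the auxiliary's benzylic C–O bond, so the lactol carbon keeps the (S) configuration fixed in 28.

**Compound list**
1 | isovanillin (3-hydroxy-4-methoxybenzaldehyde) | COc1ccc(C=O)cc1O | starting material
2 | 3-(allyloxy)-4-methoxybenzaldehyde | COc1ccc(C=O)cc1OCC=C | intermediate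
3 | 3-(allyloxy)-4-methoxyphenyl formate | COc1ccc(OC=O)cc1OCC=C | intermediate
4 | 3-(allyloxy)-4-methoxyphenol | COc1ccc(O)cc1OCC=C | intermediate
5 | 3-(allyloxy)-4,4-dimethoxycyclohexa-2,5-dien-1-one | COC1(OC)C=CC(=O)C=C1OCC=C | intermediate
6 | sodium benzenesulfinate | [Na+].[O-]S(=O)c1ccccc1 | starting material
7 | chloromethyl methyl carbonate | COC(=O)OCCl | starting material
8 | methyl (phenylsulfonyl)methyl carbonate | COC(=O)OCS(=O)(=O)c1ccccc1 | intermediate
9 | 3-(allyloxy)-4,4-dimethoxy-5-[(methoxycarbonyloxy)(phenylsulfonyl)methyl]cyclohex-2-en-1-one (racemic, configuration undefined) | COC(=O)OC(S(=O)(=O)c1ccccc1)C1CC(=O)C=C(OCC=C)C1(OC)OC | intermediate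
10 | methyl 4-(allyloxy)-2-formyl-3,3-dimethoxy-6-oxocyclohex-4-ene-1-carboxylate (racemic, configuration undefined) | COC(=O)C1C(C=O)C(OC)(OC)C(OCC=C)=CC1=O | intermediate
11 | methyl 4-(allyloxy)-2-formyl-6-hydroxy-3-methoxybenzoate | COC(=O)c1c(O)cc(OCC=C)c(OC)c1C=O | intermediate
12 | (S)-1-(2-nitrophenyl)ethanol | C[C@H](O)c1ccccc1[N+](=O)[O-] | starting material
13 | 5-(allyloxy)-7-hydroxy-4-methoxy-3-[(1S)-1-(2-nitrophenyl)ethoxy]isobenzofuran-1(3H)-one (C3 epimers) | COc1c(OCC=C)cc(O)c2c1C(O[C@@H](C)c1ccccc1[N+](=O)[O-])OC2=O | intermediate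
14 | 5-(allyloxy)-3-[(1S)-1-(2-nitrophenyl)ethoxy]isobenzofuran-1,4,7(3H)-trione (C3 epimers) | C=CCOC1=CC(=O)C2=C(C1=O)C(O[C@@H](C)c1ccccc1[N+](=O)[O-])OC2=O | intermediate
15 | 5-(allyloxy)-4,7-dihydroxy-3-[(1S)-1-(2-nitrophenyl)ethoxy]isobenzofuran-1(3H)-one (C3 epimers) | C=CCOc1cc(O)c2c(c1O)C(O[C@@H](C)c1ccccc1[N+](=O)[O-])OC2=O | intermediate
16 | cyclic phenylboronate (2-phenyl-4H-1,3,2-benzodioxaborin) of diol 17 (C3 epimers) | C=CCOc1c2COB(c3ccccc3)Oc2c2c(c1O)C(O[C@@H](C)c1ccccc1[N+](=O)[O-])OC2=O | intermediate
17 | 5-(allyloxy)-4,7-dihydroxy-6-(hydroxymethyl)-3-[(1S)-1-(2-nitrophenyl)ethoxy]isobenzofuran-1(3H)-one (C3 epimers) | C=CCOc1c(CO)c(O)c2c(c1O)C(O[C@@H](C)c1ccccc1[N+](=O)[O-])OC2=O | intermediate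
18 | acetonide of 17 across the 7-O and 6-CH2O, free 4-OH (C3 epimers) | C=CCOc1c2COC(C)(C)Oc2c2c(c1O)C(O[C@@H](C)c1ccccc1[N+](=O)[O-])OC2=O | intermediate
19 | 3-fluoro-5-methylphenol | Cc1cc(O)cc(F)c1 | starting material
20 | 4-bromo-3-fluoro-5-methylphenol | Cc1cc(O)cc(F)c1Br | intermediate
21 | 5-(allyloxy)-2-bromo-1-fluoro-3-methylbenzene | Cc1cc(OCC=C)cc(F)c1Br | intermediate
22 | [4-(allyloxy)-2-fluoro-6-methylphenyl]magnesium chloride | Cc1cc(OCC=C)cc(F)c1[Mg]Cl | intermediate
23 | allyl 4-(allyloxy)-2-fluoro-6-methylbenzoate | Cc1cc(OCC=C)cc(F)c1C(=O)OCC=C | intermediate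
24 | 3-(chloromagnesio) derivative of 23 | Cc1cc(OCC=C)c([Mg]Cl)c(F)c1C(=O)OCC=C | intermediate
25 | allyl 4-(allyloxy)-2-fluoro-3-formyl-6-methylbenzoate | Cc1cc(OCC=C)c(C=O)c(F)c1C(=O)OCC=C | intermediate
26 | diaryl ether from 18 and 25 (C3 epimers) | C=CCOc1c2COC(C)(C)Oc2c2c(c1Oc3c(C=O)c(OCC=C)cc(C)c3C(=O)OCC=C)C(O[C@@H](C)c4ccccc4[N+](=O)[O-])OC2=O | intermediate
27 | seco acid: tris-deallylated 26 (C3 epimers) | Oc1c2COC(C)(C)Oc2c2c(c1Oc3c(C=O)c(O)cc(C)c3C(=O)O)C(O[C@@H](C)c4ccccc4[N+](=O)[O-])OC2=O | intermediate
28 | depsidone with acetonide and (1S)-1-(2-nitrophenyl)ethyl acetal, (S) acetal carbon | Cc1cc(O)c(C=O)c2c1C(=O)Oc1c4COC(C)(C)Oc4c3c(c1O2)[C@@H](O[C@@H](C)c5ccccc5[N+](=O)[O-])OC3=O | intermediate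
29 | O-[(1S)-1-(2-nitrophenyl)ethyl] acetal of the target, (S) acetal carbon | Cc1cc(O)c(C=O)c2c1C(=O)Oc1c(CO)c(O)c3c(c1O2)[C@@H](O[C@@H](C)c4ccccc4[N+](=O)[O-])OC3=O | intermediate
30 | CNP0166154.1 (salazinic acid, (S)-lactol) | Cc1cc(O)c(C=O)c2c1C(=O)Oc1c(CO)c(O)c3c(c1O2)[C@@H](O)OC3=O | target

Total step count: 18. Longest linear sequence: 13 steps (1, 2, 3, 5, 6, 7, 8, 9, 14, 15, 16, 17, 18).

**Steps most likely to fail**

Step 5 (proposed new method). The sulfonyl carbanion may destroy itself by 1,2-migration of the carbonate group before it adds, or the enolate may fail to acylate so that the sequence stops at the Michael stage. The fallback uses known chemistry and makes the two C–C bonds one after the other on the aromatic ring. It sets out from phenol 4. Ortho-formylation with MgCl2/Et3N/paraformaldehyde (MeCN, reflux) at the less hindered ortho position should give 4-(allyloxy)-2-hydroxy-5-methoxybenzaldehyde F1. Pinnick oxidation (NaClO2, NaH2PO4, 2-methyl-2-butene) should give 4-(allyloxy)-2-hydroxy-5-methoxybenzoic acid F2, and MeI/KHCO3 in DMF the ester methyl 4-(allyloxy)-2-hydroxy-5-methoxybenzoate F3. TBSCl/imidazole should give methyl 4-(allyloxy)-2-[(tert-butyldimethylsilyl)oxy]-5-methoxybenzoate F4. Magnesiation with TMPMgCl·LiCl at the CH between the ester and the methoxy group, then DMF, should give methyl 4-(allyloxy)-6-[(tert-butyldimethylsilyl)oxy]-2-formyl-3-methoxybenzoate F5. TBAF/AcOH removes the silyl group and the route is rejoined at 11.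

Step 8. The hydrogen-bonded, acyl-substituted phenol ring may be too poor a nucleophile for the boronate to C-alkylate, or the benzylic boronate may condense further to diarylmethanes. The fallback sets out from 15. Ortho-formylation with MgCl2/Et3N/paraformaldehyde should give 5-(allyloxy)-6-formyl-4,7-dihydroxy-3-[(1S)-1-(2-nitrophenyl)ethoxy]isobenzofuran-1(3H)-one F6. NaBH4 (MeOH, 0 °C) reduces only the aldehyde and gives diol 17, which is ketalised as in step 9 (without pinacol) to rejoin the route at 18.

Step 7. The electron-poor quinone may be hydrated or over-oxidised before it is reduced. The fallback sets out from 11. Chelation-controlled cleavage of the methoxy group ortho to the formyl group with MgI2·OEt2 (toluene, 60 °C) should give methyl 4-(allyloxy)-2-formyl-3,6-dihydroxybenzoate F7. Pseudo-ester formation with 12 under the conditions of step 6 then gives 15 directly.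

**Further compounds**
F1 | step 5 | 4-(allyloxy)-2-hydroxy-5-methoxybenzaldehyde | COc1cc(C=O)c(O)cc1OCC=C
F2 | step 5 | 4-(allyloxy)-2-hydroxy-5-methoxybenzoic acid | COc1cc(C(=O)O)c(O)cc1OCC=C
F3 | step 5 | methyl 4-(allyloxy)-2-hydroxy-5-methoxybenzoate | COC(=O)c1cc(OC)c(OCC=C)cc1O
F4 | step 5 | methyl 4-(allyloxy)-2-[(tert-butyldimethylsilyl)oxy]-5-methoxybenzoate | COC(=O)c1cc(OC)c(OCC=C)cc1O[Si](C)(C)C(C)(C)C
F5 | step 5 | methyl 4-(allyloxy)-6-[(tert-butyldimethylsilyl)oxy]-2-formyl-3-methoxybenzoate | COC(=O)c1c(C=O)c(OC)c(OCC=C)cc1O[Si](C)(C)C(C)(C)C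
F6 | step 8 | 5-(allyloxy)-6-formyl-4,7-dihydroxy-3-[(1S)-1-(2-nitrophenyl)ethoxy]isobenzofuran-1(3H)-one (C3 epimers) | C=CCOc1c(C=O)c(O)c2c(c1O)C(O[C@@H](C)c1ccccc1[N+](=O)[O-])OC2=O
F7 | step 7 | methyl 4-(allyloxy)-2-formyl-3,6-dihydroxybenzoate | COC(=O)c1c(O)cc(OCC=C)c(O)c1C=O
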